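**Retrosynthetic overview**
- Ring C (the 4-pyranone) is the only ring that is built, and it is closed last by forming the aryl–oxygen bond O1–C8a: the enolate oxygen of an α-formyl deoxybenzoin displaces an ortho fluorine, with ethyl formate supplying C2 and O1.
- The deoxybenzoin is cut at the CH2–aryl bond: Pd-catalysed α-arylation of a 2-fluoro-4-methoxy-3-prenyl acetophenone with a commercial bromotrimethoxybenzene (ring B bought intact).
- The acetyl group comes from Br/Mg exchange and Weinreb acylation. The prenyl group comes from lithiation between F and OMe of a commercial bromofluoroanisole (ring A bought intact).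
- The fluorine does double duty: it directs the prenylation and is the leaving group of the ring closure.

Assumption: the target has no stereocentre and no stereogenic double bond (the prenyl alkene carries two identical methyl groups), so the "single enantiomer" is the achiral compound itself and no stereocontrol is needed.

**Step 1**
Reactants: 1 1-bromo-2-fluoro-4-methoxybenzene (4-bromo-3-fluoroanisole); 2 1-bromo-3-methylbut-2-ene (prenyl bromide)
Product: 4 1-bromo-2-fluoro-4-methoxy-3-(3-methylbut-2-en-1-yl)benzene, via aryllithium 3 (not isolated)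
Conditions: LDA (1.1 equiv), THF, −78 °C, 1 h; then 2 (1.3 equiv), −78 → −40 °C; aq NH4Cl
Reagents that add atoms: none
Why: Directed ortho-metalation removes the ring proton flanked by F and OMe (by far the most acidic; LDA does not exchange the bromine), the aryllithium is kept cold so that it cannot lose LiF to an aryne, and it attacks the unhindered CH2 terminus of prenyl bromide (SN2) to give the linear prenyl arene.

**Step 2**
Reactants: 4 1-bromo-2-fluoro-4-methoxy-3-(3-methylbut-2-en-1-yl)benzene
Product: 7 1-[2-fluoro-4-methoxy-3-(3-methylbut-2-en-1-yl)phenyl]ethan-1-one, via arylmagnesium chloride 5 (not isolated), via tetrahedral magnesium adduct 6 (not isolated)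
Conditions: iPrMgCl·LiCl (1.1 equiv), THF, 0 °C, 2 h; MeC(O)N(OMe)Me (1.3 equiv), 0 °C → rt; cold 1 M HCl
Reagents that add atoms: N-methoxy-N-methylacetamide, CC(=O)N(C)OC
Why: Halogen–magnesium exchange with the turbo-Grignard reagent (accelerated by the ortho fluorine) is followed by a Weinreb ketone synthesis, in which the chelated adduct 6 blocks over-addition and collapses to the methyl ketone only on acidic work-up.

**Step 3**
Reactants: 7 1-[2-fluoro-4-methoxy-3-(3-methylbut-2-en-1-yl)phenyl]ethan-1-one; 8 1-bromo-2,4,5-trimethoxybenzene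
Product: 9 1-[2-fluoro-4-methoxy-3-(3-methylbut-2-en-1-yl)phenyl]-2-(2,4,5-trimethoxyphenyl)ethan-1-one
Conditions: 8 (1.1 equiv), Pd2(dba)3 (1.5 mol%), Xantphos (3.6 mol%), K3PO4 (2.3 equiv), toluene, 90 °C
Reagents that add atoms: none
Why: This is a Buchwald–Hartwig-type Pd-catalysed α-arylation of a methyl ketone enolate; the weak base K3PO4 spares the C–F bond and the prenyl group, and the ortho-methoxy aryl group together with the more acidic, enolised product suppresses diarylation.

**Step 4**
Reactants: 9 1-[2-fluoro-4-methoxy-3-(3-methylbut-2-en-1-yl)phenyl]-2-(2,4,5-trimethoxyphenyl)ethan-1-one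
Product: 11 prebarbigerone, 7-methoxy-8-(3-methylbut-2-en-1-yl)-3-(2,4,5-trimethoxyphenyl)-4H-chromen-4-one, via potassium formyl enolate 10 (not isolated)
Conditions: KOtBu (0.98 equiv), HCO2Et (5 equiv), THF, 0 °C → rt; evaporate; dry DMSO (0.05 M), 18-crown-6 (10 mol%), 110 °C
Reagents that add atoms: ethyl formate, CCOC=O
Why: Proposed new method: a formylative SNAr annulation in which ethyl formate delivers both C2 and the ring oxygen O1 — Claisen C-formylation of the benzylic ketone gives the potassium Z-enolate 10 of the 2-aryl-3-oxopropanal, whose terminal enolate oxygen (left poorly solvated in DMSO/18-crown-6) attacks the C–F carbon ortho to the ketone through a six-membered Meisenheimer-type transition state and expels fluoride irreversibly, forming the O1–C8a bond and the aromatic 4-pyranone; the closest known reaction types are the base-mediated intramolecular SNAr O-arylation of 1-(2-fluoroaryl)-1,3-diketone enolates to flavones and the Grohe cycloaracylation of 2-fluorobenzoyl enaminones to 4-quinolones, extended here to a 2-unsubstituted 3-aryl chromone on a donor-substituted fluoroarene, and the slight deficit of KOtBu leaves no free alkoxide that could isomerise the prenyl group or open the chromone.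

**Compound list**
1 | 1-bromo-2-fluoro-4-methoxybenzene | COc1ccc(Br)c(F)c1 | starting material
2 | 1-bromo-3-methylbut-2-ene (prenyl bromide) | CC(C)=CCBr | starting material
3 | (3-bromo-2-fluoro-6-methoxyphenyl)lithium | [Li]c1c(OC)ccc(Br)c1F | intermediate
4 | 1-bromo-2-fluoro-4-methoxy-3-(3-methylbut-2-en-1-yl)benzene | COc1ccc(Br)c(F)c1CC=C(C)C | intermediate
5 | [2-fluoro-4-methoxy-3-(3-methylbut-2-en-1-yl)phenyl]magnesium chloride (LiCl complex) | COc1ccc([Mg]Cl)c(F)c1CC=C(C)C | intermediate
6 | chloromagnesium 1-[2-fluoro-4-methoxy-3-(3-methylbut-2-en-1-yl)phenyl]-1-[methoxy(methyl)amino]ethan-1-olate (racemic, transient) | COc1ccc(C(C)(O[Mg]Cl)N(C)OC)c(F)c1CC=C(C)C | intermediate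
7 | 1-[2-fluoro-4-methoxy-3-(3-methylbut-2-en-1-yl)phenyl]ethan-1-one | COc1ccc(C(C)=O)c(F)c1CC=C(C)C | intermediate
8 | 1-bromo-2,4,5-trimethoxybenzene | COc1cc(OC)c(Br)cc1OC | starting material
9 | 1-[2-fluoro-4-methoxy-3-(3-methylbut-2-en-1-yl)phenyl]-2-(2,4,5-trimethoxyphenyl)ethan-1-one | COc1ccc(C(=O)Cc2cc(OC)c(OC)cc2OC)c(F)c1CC=C(C)C | intermediate
10 | potassium (Z)-3-[2-fluoro-4-methoxy-3-(3-methylbut-2-en-1-yl)phenyl]-3-oxo-2-(2,4,5-trimethoxyphenyl)prop-1-en-1-olate | [K+].[O-]/C=C(/c1cc(OC)c(OC)cc1OC)C(=O)c1ccc(OC)c(CC=C(C)C)c1F | intermediate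
11 | prebarbigerone, 7-methoxy-8-(3-methylbut-2-en-1-yl)-3-(2,4,5-trimethoxyphenyl)-4H-chromen-4-one (achiral) | COc1cc(OC)c(-c2coc3c(CC=C(C)C)c(OC)ccc3c2=O)cc1OC | target

**Summary**
Total step count: 4. Longest linear sequence: 4 steps (1 → 4 → 7 → 9 → 11).

**Steps most likely to fail, with fallbacks**

Step 4 (the proposed new ring closure). The fluoroarene is electron-rich and the ketone that should activate it is part of the enolate, so the SNAr may be slow or may not compete with deformylation. The fallback uses known chemistry and moves the ring closure to the O1–C2 bond. It sets out from 9 and returns at 11.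
- Ketone 9 is condensed with NH2OH·HCl (pyridine, EtOH, 60 °C) to the oxime 1-[2-fluoro-4-methoxy-3-(3-methylbut-2-en-1-yl)phenyl]-2-(2,4,5-trimethoxyphenyl)ethan-1-one oxime F4 (E/Z mixture).
- The oximate oxygen displaces the ortho fluorine in a five-membered closure (KOH, aqueous dioxane, reflux), the standard route from 2-fluoroaryl ketoximes to 1,2-benzisoxazoles. This gives 6-methoxy-7-(3-methylbut-2-en-1-yl)-3-[(2,4,5-trimethoxyphenyl)methyl]-1,2-benzoxazole F5.
- Reductive N–O cleavage (Mo(CO)6, MeCN/H2O, 80 °C, which leaves the prenyl alkene alone) gives the ketimine 2-[1-imino-2-(2,4,5-trimethoxyphenyl)ethyl]-5-methoxy-6-(3-methylbut-2-en-1-yl)phenol F6.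
- F6 hydrolyses in the aqueous medium to 1-[2-hydroxy-4-methoxy-3-(3-methylbut-2-en-1-yl)phenyl]-2-(2,4,5-trimethoxyphenyl)ethan-1-one F7.
- Heating F7 with DMF dimethyl acetal (toluene, 90 °C) gives the enaminone 3-(dimethylamino)-1-[2-hydroxy-4-methoxy-3-(3-methylbut-2-en-1-yl)phenyl]-2-(2,4,5-trimethoxyphenyl)prop-2-en-1-one F8, which closes with loss of dimethylamine to 11.

Step 1 (lithiation and prenylation). The ortho-fluoro aryllithium must be alkylated below about −50 °C to avoid aryne formation, and prenyl bromide could react sluggishly or partly at its tertiary terminus. The fallback sets out from 1 and returns at 4. The same aryllithium 3 is trapped with allyl bromide, which is faster and has no regiochemical ambiguity, to give 1-bromo-2-fluoro-4-methoxy-3-(prop-2-en-1-yl)benzene F1. Olefin cross-metathesis of F1 with excess 2-methylbut-2-ene (Grubbs second-generation catalyst, CH2Cl2, 40 °C) then installs the prenyl terminus and gives 4.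

Step 3 (α-arylation). An electron-rich, ortho-substituted aryl bromide and a base-sensitive 2-fluoro ketone may give low conversion or side reactions at C–F. The fallback forms the aryl–acyl bond instead of the CH2–aryl bond and needs no palladium. It sets out from 4 and returns at 9, replacing steps 2 and 3. Purchased 2-(2,4,5-trimethoxyphenyl)acetic acid F2 is converted (CDI, then MeNHOMe·HCl, CH2Cl2) into N-methoxy-N-methyl-2-(2,4,5-trimethoxyphenyl)acetamide F3. Grignard reagent 5, made from 4 as in step 2, is added to F3 at −20 °C (kept cold to limit enolisation of the amide), and acidic work-up gives 9.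

**Further compounds**
F1 | step 1 | 1-bromo-2-fluoro-4-methoxy-3-(prop-2-en-1-yl)benzene | COc1ccc(Br)c(F)c1CC=C
F2 | step 3 | 2-(2,4,5-trimethoxyphenyl)acetic acid (purchased) | COc1cc(OC)c(CC(=O)O)cc1OC
F3 | step 3 | N-methoxy-N-methyl-2-(2,4,5-trimethoxyphenyl)acetamide | COc1cc(OC)c(CC(=O)N(C)OC)cc1OC
F4 | step 4 | 1-[2-fluoro-4-methoxy-3-(3-methylbut-2-en-1-yl)phenyl]-2-(2,4,5-trimethoxyphenyl)ethan-1-one oxime (E/Z mixture) | COc1ccc(C(Cc2cc(OC)c(OC)cc2OC)=NO)c(F)c1CC=C(C)C
F5 | step 4 | 6-methoxy-7-(3-methylbut-2-en-1-yl)-3-[(2,4,5-trimethoxyphenyl)methyl]-1,2-benzoxazole | COc1ccc2c(Cc3cc(OC)c(OC)cc3OC)noc2c1CC=C(C)C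
F6 | step 4 | 2-[1-imino-2-(2,4,5-trimethoxyphenyl)ethyl]-5-methoxy-6-(3-methylbut-2-en-1-yl)phenol | COc1ccc(C(=N)Cc2cc(OC)c(OC)cc2OC)c(O)c1CC=C(C)C
F7 | step 4 | 1-[2-hydroxy-4-methoxy-3-(3-methylbut-2-en-1-yl)phenyl]-2-(2,4,5-trimethoxyphenyl)ethan-1-one | COc1ccc(C(=O)Cc2cc(OC)c(OC)cc2OC)c(O)c1CC=C(C)C
F8 | step 4 | 3-(dimethylamino)-1-[2-hydroxy-4-methoxy-3-(3-methylbut-2-en-1-yl)phenyl]-2-(2,4,5-trimethoxyphenyl)prop-2-en-1-one (alkene geometry not fixed) | COc1ccc(C(=O)C(=CN(C)C)c2cc(OC)c(OC)cc2OC)c(O)c1CC=C(C)C
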